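## Plan
1. Cuts: first the ester C–O bonds at O3 and O9 (acyl donor hex-2-ynoic acid, a latent (Z)-hex-2-enoyl group), then C8–O, then C7–C11, and last C4–C5 together with C1–C10.
2. Enabling feature: ring A holds the methyl-bearing methine C4 and the methylated quaternary C5 next to the ring-fusion carbon C10. O3 lies para to C10, and O9 sits on the ring B carbon bonded to C10. Ring A is therefore the [4+2] adduct of a C1–C4 diene oxygenated at C3 with the C5=C10 alkene of a ring B enone whose carbonyl is C9.
3. Forward order: ring B is bought as 3-methylcyclohex-2-enone and ring A closes in step 2. Ring B is then elaborated (C10, C7=C8, C7–C11, O8, C9) while C3 rests as its enol silane. Ring A is finished next (C4, C3), and the two acyl groups are attached and semihydrogenated.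
4. Stereochemistry: C5 comes from the chiral boron catalyst, and the axial C14 methyl on C5 relays it to the other centres. C10 and C4 are set by equilibration, C7 and C8 by attack on the α-face opposite C14, C9 by hydride anti to an axial 8α-silyloxy group, and C3 by dissolving-metal reduction to the equatorial alcohol. The Z alkenes come from syn addition of H2 to the ynoates.

Key step: step 2

Convention: target (eremophilane) numbering is used for all bicyclic compounds; β is the face of C14 and α the opposite face.

Assumption: the sense of induction in step 2 is taken from the usual binding model of the cation (boron on the carbonyl oxygen, C10–H in contact with the ring oxygen, one phenyl group over the rear face). Should the opposite face react, the equally available catalyst from (R)-diphenylprolinol is used with no other change.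

## Route

**Step 1**
Reactants: 1 pent-1-en-3-one
Product: 2 (Z)-3-(triisopropylsilyloxy)penta-1,3-diene
Conditions: i-Pr3SiOTf, Et3N, CH2Cl2, 0 °C
Reagents that add atoms: triisopropylsilyl trifluoromethanesulfonate, CC(C)[Si](C(C)C)(C(C)C)OS(=O)(=O)C(F)(F)F
Why: Soft enolisation (silyl triflate and amine) can only remove a proton from the CH2 of the ethyl branch, and the arrangement that keeps the methyl group away from the vinyl group should give the (Z)-enol silane, whose methyl points outward in the s-cis diene.

**Step 2**
Reactants: 2 (Z)-3-(triisopropylsilyloxy)penta-1,3-diene; 3 3-methylcyclohex-2-en-1-one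
Product: 4 cis-fused endo adduct (C9 ketone, C2=C3 enol silane, C14 β, H10 β, C15 α)
Conditions: (S)-3,3-diphenyl-1-(o-tolyl)tetrahydro-1H,3H-pyrrolo[1,2-c][1,3,2]oxazaborole (20 mol %), HNTf2 (17 mol %), 2 (2 equiv), CH2Cl2 (concentrated), −20 → 23 °C
Reagents that add atoms: none
Why: Proposed new method: the cation formed from the oxazaborolidine and HNTf2 binds the carbonyl oxygen of 3 at boron on the side of C10–H, lowers the enone LUMO and covers one face with a phenyl group, so that 2 meets the open α-face (Si at C5 and at C10), and C4, the nucleophilic terminus of the enol silane, bonds to the β-carbon C5 ahead of C1–C10 in a concerted but strongly asynchronous [4+2] cycloaddition whose stepwise limit, Mukaiyama–Michael addition followed by Michael closure, ends in the same product. The closest known reaction types are the oxazaborolidinium-catalysed Diels–Alder addition of 2-silyloxydienes to 2-cycloalkenones without a β-substituent and the achiral aluminium-halide-promoted addition of such dienes to 3-methylcyclohex-2-enone; new is the action of the chiral boron cation on a β,β-disubstituted enone with formation of a quaternary carbon. Ring A closes as a six-membered carbocycle by intermolecular, suprafacial [4+2] addition and retains the C2=C3 enol silane. C5 is set by the catalyst through the choice of enone face, C10 by the suprafacial addition to the ring alkene (cis fusion, H10 β), and C4 by the endo position of ring B under the diene combined with the outward methyl of the (Z)-diene (C15 α, anti to C14). The step needs enantioface selectivity and para regiochemistry: the first rests on the catalyst, kept in slight excess over HNTf2 so that no free acid can turn 2 into an achiral silyl triflimide catalyst, the second on the 3-silyloxy group, whose donor effect makes C4 the nucleophilic end and matches it with the electrophilic C5. Diastereocontrol at C4 and C10 is not critical, since both centres are equilibrated later (steps 9 and 3).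

**Step 3**
Reactants: 4 cis-fused endo adduct
Product: 5 trans-fused ketone (H10 α)
Conditions: NaOMe (0.2 equiv), MeOH–THF, 23 °C
Reagents that add atoms: none
Why: Base-catalysed epimerisation through the C9–C10 enolate is under thermodynamic control, and the trans-fused ketone should prevail because the cis isomer must place C15 either against the bulky silyloxy group (A1,2 strain) or syn-axial to C9, whereas in 5 the pseudoaxial C15 meets only H10, and C4 cannot change while C3 is an enol silane.

**Step 4**
Reactants: 5 trans-fused ketone
Product: 7 trans-fused C7=C8 enone, via lithium C8=C9 enolate 6 (not isolated)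
Conditions: LiN(i-Pr)2, THF, −78 °C; then PhS(Cl)=Nt-Bu, −78 °C
Reagents that add atoms: none
Why: Kinetic deprotonation takes the C8 methylene rather than the C10 methine, and the Mukaiyama dehydrogenation (attack of the enolate on sulfur, then syn elimination of the sulfenamide) gives the enone at low temperature without touching the neutral triisopropylsilyl enol ether.

**Step 5**
Reactants: 7 trans-fused C7=C8 enone; 8 isopropenylmagnesium bromide
Product: 9 7α-isopropenyl C8=C9 trimethylsilyl enol ether
Conditions: 8 (2 equiv), CuBr·SMe2 (20 mol %), Me3SiCl, DMPU, THF, −78 °C; Et3N, cold aq NaHCO3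
Reagents that add atoms: isopropenylmagnesium bromide (8), C=C(C)[Mg]Br; chlorotrimethylsilane, C[Si](C)(C)Cl
Why: In this copper-catalysed, chlorosilane-accelerated conjugate addition the axial C14 methyl of the rigid trans-fused enone stands 1,3 to C7 and closes the β-face, so the isopropenyl group should enter from the α-face and end equatorial, while silylation fixes the C8=C9 enolate regiospecifically.

**Step 6**
Reactants: 9 7α-isopropenyl C8=C9 trimethylsilyl enol ether
Product: 11 8α-hydroxy 9-ketone, via lithium C8=C9 enolate 10 (not isolated)
Conditions: MeLi, THF, 0 °C; then 2-(phenylsulfonyl)-3-phenyloxaziridine, −78 °C; H2O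
Reagents that add atoms: 2-(phenylsulfonyl)-3-phenyloxaziridine, O=S(=O)(c1ccccc1)N1OC1c1ccccc1
Why: MeLi cleaves only the trimethylsilyl enol ether to the regiodefined lithium enolate, and the Davis α-hydroxylation should deliver oxygen along the axial direction from the α-face, which is stereoelectronically preferred and turned away from C14, while the neutral enol silane and the isopropenyl group are inert to the oxaziridine at −78 °C.

**Step 7**
Reactants: 11 8α-hydroxy 9-ketone
Product: 12 8α-(tert-butyldimethylsilyloxy) 9-ketone
Conditions: t-BuMe2SiOTf, 2,6-lutidine, CH2Cl2, −78 → 0 °C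
Reagents that add atoms: tert-butyldimethylsilyl trifluoromethanesulfonate, CC(C)(C)[Si](C)(C)OS(=O)(=O)C(F)(F)F
Why: Silylation of a hindered secondary alcohol with a silyl triflate and 2,6-lutidine is standard, is too weakly basic to disturb the labile C8 centre, and installs the bulky axial group that steers step 8.

**Step 8**
Reactants: 12 8α-(tert-butyldimethylsilyloxy) 9-ketone
Product: 13 9α-alcohol
Conditions: NaBH4, CeCl3·7H2O, MeOH–THF, −78 → −20 °C
Reagents that add atoms: none
Why: In this Luche-type reduction with a small hydride the axial 8α-silyloxy group blocks the equatorial (α) trajectory and, as the polar Felkin–Anh substituent, favours attack anti to its C–O bond, so hydride should arrive axially from the β-face in spite of C14 and give the equatorial 9α-alcohol cis to O8.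

**Step 9**
Reactants: 13 9α-alcohol
Product: 15 8α,9α-dihydroxy-4β-methyl 3-ketone, via 4α-methyl keto diol 14 (not isolated)
Conditions: n-Bu4NF, THF, 23 °C; then NaOMe (0.3 equiv), MeOH, 23 °C
Reagents that add atoms: none
Why: Fluoride cleaves both Si–O bonds (the enol silane gives the C3 ketone by protonation at C2, the silyl ether gives the alcohol), and methoxide then equilibrates C4 through the C3–C4 enolate to the equatorial 4β-methyl epimer, which arises by axial protonation on the open α-face and is free of the syn-axial contacts with H2 and H10, any remaining 4α-epimer being resubmitted.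

**Step 10**
Reactants: 15 8α,9α-dihydroxy-4β-methyl 3-ketone
Product: 16 3α,8α,9α-triol
Conditions: Li, NH3(l)–THF, EtOH, −78 °C
Reagents that add atoms: none
Why: Dissolving-metal reduction of a cyclohexanone gives the more stable carbinol, here the equatorial 3α-alcohol trans to C15, whereas hydride reagents would be pushed by the syn-axial C14 to the α-face and give the axial epimer, and the isolated 1,1-disubstituted alkene is inert.

**Step 11**
Reactants: 16 3α,8α,9α-triol; 17 hex-2-ynoic acid
Product: 18 3,9-bis(hex-2-ynoate) with free 8α-hydroxyl
Conditions: 17 (2.2 equiv), DCC, DMAP (10 mol %), CH2Cl2, −20 → 0 °C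
Reagents that add atoms: hex-2-ynoic acid (17), CCCC#CC(=O)O
Why: Steglich esterification with a limited amount of acid should acylate the two equatorial hydroxyls at C3 and C9, while the axial 8α-hydroxyl, flanked by the isopropenyl group and the C9 ester and syn-axial to H6 and H10, stays free, in line with the usual equatorial-over-axial preference of cis-1,2-diols.

**Step 12**
Reactants: 18 3,9-bis(hex-2-ynoate)
Product: 19 target CNP0420276.1
Conditions: H2 (1 atm), Pd/CaCO3 poisoned with Pb(OAc)2, quinoline, EtOAc, 23 °C
Reagents that add atoms: none
Why: Lindlar semihydrogenation adds H2 syn to each conjugated alkyne and gives the two (Z)-enoates, the poisoned palladium surface with quinoline leaving the isopropenyl group and the new enoates unreduced.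

## Compound list
1 | pent-1-en-3-one | C=CC(=O)CC | starting material
2 | (Z)-3-(triisopropylsilyloxy)penta-1,3-diene | C=C/C(O[Si](C(C)C)(C(C)C)C(C)C)=C/C | intermediate
3 | 3-methylcyclohex-2-en-1-one | CC1=CC(=O)CCC1 | starting material
4 | (4aR,5S,8aS)-4a,5-dimethyl-6-(triisopropylsilyloxy)-3,4,4a,5,8,8a-hexahydronaphthalen-1(2H)-one; cis-fused, C14 β, H10 β, C15 α | C1C[C@]2(C)[C@H](C)C(O[Si](C(C)C)(C(C)C)C(C)C)=CC[C@@H]2C(=O)C1 | intermediate
5 | (4aR,5S,8aR)-4a,5-dimethyl-6-(triisopropylsilyloxy)-3,4,4a,5,8,8a-hexahydronaphthalen-1(2H)-one; trans-fused, H10 α | C1C[C@]2(C)[C@H](C)C(O[Si](C(C)C)(C(C)C)C(C)C)=CC[C@H]2C(=O)C1 | intermediate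
6 | lithium C8=C9 enolate of 5 | [Li+].C1C[C@]2(C)[C@H](C)C(O[Si](C(C)C)(C(C)C)C(C)C)=CC[C@H]2C([O-])=C1 | intermediate
7 | (4aR,5S,8aR)-4a,5-dimethyl-6-(triisopropylsilyloxy)-4a,5,8,8a-tetrahydronaphthalen-1(4H)-one; trans-fused C7=C8 enone | O=C1C=CC[C@]2(C)[C@H](C)C(O[Si](C(C)C)(C(C)C)C(C)C)=CC[C@@H]12 | intermediate
8 | isopropenylmagnesium bromide | C=C(C)[Mg]Br | starting material
9 | 7α-isopropenyl-4α,5β-dimethyl-9-(trimethylsilyloxy)-3-(triisopropylsilyloxy)-10αH-octala-2,8-diene | C=C(C)[C@@H]1C[C@]2(C)[C@H](C)C(O[Si](C(C)C)(C(C)C)C(C)C)=CC[C@H]2C(O[Si](C)(C)C)=C1 | intermediate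
10 | lithium C8=C9 enolate derived from 9 | [Li+].C=C(C)[C@@H]1C[C@]2(C)[C@H](C)C(O[Si](C(C)C)(C(C)C)C(C)C)=CC[C@H]2C([O-])=C1 | intermediate
11 | 8α-hydroxy-7α-isopropenyl-4α,5β-dimethyl-3-(triisopropylsilyloxy)-10αH-octal-2-en-9-one | C=C(C)[C@@H]1C[C@]2(C)[C@H](C)C(O[Si](C(C)C)(C(C)C)C(C)C)=CC[C@H]2C(=O)[C@@H]1O | intermediate
12 | 8α-tert-butyldimethylsilyl ether of 11 | C=C(C)[C@@H]1C[C@]2(C)[C@H](C)C(O[Si](C(C)C)(C(C)C)C(C)C)=CC[C@H]2C(=O)[C@@H]1O[Si](C)(C)C(C)(C)C | intermediate
13 | 9α-alcohol of 12 (8α-silyloxy axial, 9α-hydroxyl equatorial) | C=C(C)[C@@H]1C[C@]2(C)[C@H](C)C(O[Si](C(C)C)(C(C)C)C(C)C)=CC[C@H]2[C@H](O)[C@@H]1O[Si](C)(C)C(C)(C)C | intermediate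
14 | 8α,9α-dihydroxy-7α-isopropenyl-4α,5β-dimethyl-10αH-decalin-3-one | C=C(C)[C@@H]1C[C@]2(C)[C@H](C)C(=O)CC[C@H]2[C@H](O)[C@@H]1O | intermediate
15 | 8α,9α-dihydroxy-7α-isopropenyl-4β,5β-dimethyl-10αH-decalin-3-one | C=C(C)[C@@H]1C[C@]2(C)[C@@H](C)C(=O)CC[C@H]2[C@H](O)[C@@H]1O | intermediate
16 | 7α-isopropenyl-4β,5β-dimethyl-10αH-decalin-3α,8α,9α-triol | C=C(C)[C@@H]1C[C@]2(C)[C@@H](C)[C@H](O)CC[C@H]2[C@H](O)[C@@H]1O | intermediate
17 | hex-2-ynoic acid | CCCC#CC(=O)O | starting material
18 | 3α,9α-bis(hex-2-ynoyloxy) derivative of 16, 8α-hydroxyl free | C=C(C)[C@@H]1C[C@]2(C)[C@@H](C)[C@H](OC(=O)C#CCCC)CC[C@H]2[C@H](OC(=O)C#CCCC)[C@@H]1O | intermediate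
19 | (3R,4R,5R,7S,8R,9S,10R)-8-hydroxyeremophil-11-ene-3,9-diyl bis[(Z)-hex-2-enoate] (eremophilane numbering) | C=C(C)[C@@H]1C[C@]2(C)[C@@H](C)[C@H](OC(=O)/C=C\CCC)CC[C@H]2[C@H](OC(=O)/C=C\CCC)[C@@H]1O | target

## Step count and risks
Total steps: 12. Longest linear sequence: 12 (from 1).

**Risk 1, step 2.**
- What may go wrong: the β-methyl group may slow the cycloaddition so much that desilylation or oligomerisation of the diene overtakes the catalysed path. A racemic background reaction started by adventitious silyl triflimide could do the same. Either would cost conversion or enantiopurity.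
- Fallback (known chemistry): racemic cycloaddition followed by resolution. Starting from 2 and 3, the cycloaddition is run with the achiral Lewis acid AlBr3 containing a little AlMe3 as proton scavenger, in toluene–CH2Cl2 at about 0 °C. These conditions are established for hindered 2-silyloxydienes and 3-methylcyclohex-2-enone.
- This gives 4 as the racemate, that is together with the mirror-image adduct F1. Equilibration as in step 3 gives 5 together with the mirror-image trans ketone F2.
- Preparative chromatography on a chiral stationary phase separates the two, and the route is rejoined at 5.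

**Risk 2, step 5.**
- What may go wrong: the stereoelectronic preference for axial entry through a chair-like transition state may compete with steric approach control, so that facial selectivity at C7 is poor or reversed.
- Fallback: ligand control replaces substrate control. Starting from 7, a Hayashi–Miyaura addition of isopropenylboronic acid pinacol ester is run with [Rh(OH)((R)-BINAP)]2 in dioxane–water at 40 °C.
- (R)-BINAP is the antipode that, by the usual quadrant model, places an alkenyl group on the α-face ((R) at C7). The product is the 7α-isopropenyl 9-ketone F3.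
- LiN(i-Pr)2 in THF at −78 °C then deprotonates C8 and gives the lithium enolate 10, where the route is rejoined within step 6.

**Risk 3, step 8.**
- What may go wrong: the syn-axial C14 methyl may outweigh the shielding by the 8α-silyloxy group, so that hydride arrives from the α-face and facial selectivity at C9 is lost.
- Fallback: thermodynamic control replaces kinetic control. Starting from 12, reduction is carried out without regard to the face, and the product containing the axial 9β-alcohol F4 is equilibrated by reversible hydrogen transfer.
- The catalyst is (η5-C5Ph5)Ru(CO)2Cl with catalytic KOt-Bu in toluene, the alcohol-racemisation system of dynamic kinetic resolutions.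
- The hydroxyl of F4 is syn-axial to C14, so the equilibrium should lie on the side of the equatorial alcohol 13, where the route is rejoined.

## Further compounds
F1 | step 2 | (4aS,5R,8aR)-4a,5-dimethyl-6-(triisopropylsilyloxy)-3,4,4a,5,8,8a-hexahydronaphthalen-1(2H)-one, mirror image of 4 | C1C[C@@]2(C)[C@@H](C)C(O[Si](C(C)C)(C(C)C)C(C)C)=CC[C@H]2C(=O)C1
F2 | step 2 | (4aS,5R,8aS)-4a,5-dimethyl-6-(triisopropylsilyloxy)-3,4,4a,5,8,8a-hexahydronaphthalen-1(2H)-one, mirror image of 5 | C1C[C@@]2(C)[C@@H](C)C(O[Si](C(C)C)(C(C)C)C(C)C)=CC[C@@H]2C(=O)C1
F3 | step 5 | 7α-isopropenyl-4α,5β-dimethyl-3-(triisopropylsilyloxy)-10αH-octal-2-en-9-one | C=C(C)[C@@H]1C[C@]2(C)[C@H](C)C(O[Si](C(C)C)(C(C)C)C(C)C)=CC[C@H]2C(=O)C1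
F4 | step 8 | 9β-epimer of 13 (axial 9β-hydroxyl) | C=C(C)[C@@H]1C[C@]2(C)[C@H](C)C(O[Si](C(C)C)(C(C)C)C(C)C)=CC[C@H]2[C@@H](O)[C@@H]1O[Si](C)(C)C(C)(C)C
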